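The readings stem from a simulated flask from invented constants; noise was put on by code.

If you want a flask's end from its early readings, hold the time you give it against the time its pace needs to spend the charge.

| flask | E | X | G | temperature | remark | time |
|---|---|---|---|---|---|---|
| theta | 0.20 M | 1.05 equiv | 2 mM | 31 °C | run made earlier |  |
| epsilon | 0.20 M | 1.05 equiv | 8 mM | 45 °C | run made earlier |  |
| north-west | 0.20 M | 1.05 equiv | 4.00 mM | 25 °C |  | 8.0 min |
| south-east | 0.20 M | 1.05 equiv | 4.00 mM | 50 °C |  | 8.0 min |

- theta (time / min: J / %): 0.833: 0; 2.50: 6.0; 4.00: 10.3; 6.00: 15.2; 10.0: 29.0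
- epsilon (time / min: J / %): 0.333: 1.6; 1.00: 6.7; 1.33: 8.2; 2.00: 16.0; 4.00: 29.4

(standard deviation of a reading: 1 percentage point)

- the best flask by amount of J, in percent of the E charged; "all alike" if 1.5 percentage points covers them all (north-west / south-east / all alike)
- amount of J at the end, in percent of the E charged, north-west
- amount of J at the end, in percent of the E charged, south-east



Start with the end state. X stands at 1.05 equiv, so if J takes one X per E and nothing else uses either, E is the limiting reagent and your ceiling is the whole charge. Now climb the ladder of times, fastest first. Any start-up lag is short: theta reads 0% at 0.833 min but 6.0% at 2.50 min. Next comes the time you give, 8.0 min. Above it stands the spend time, the minutes a straight line at the run's pace takes to turn the whole charge of E into J. Epsilon, from its second reading to its last, gives 13.2 min, and that is the quantity to carry. Theta gives a longer 32.6 min.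

So my reckoning runs like this. North-west, cooler than theta, should stay under the 24.5% of theta's line. South-east, hotter than epsilon, has 60.6% on epsilon's line. But epsilon's pace falls from 0.0930 min⁻¹ to 0.0670 min⁻¹ of the charge, a weak bend given a scatter of 1 percentage point. I therefore expect south-east under that mark, yet ahead of north-west.

The forecast, on its own grounds, that “the G order is probably low”, says south-east, with 20% (11% to 36%) in north-west and 60% (36% to 85%) in south-east.

The flasks give 12.0% in north-west and 35.9% in south-east, so south-east leads.

    Z → Q (k = 0.0500 min⁻¹, Ea = 98.0 kJ mol⁻¹)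
    E ⇌ L (K = 0.330, k = 0.140 min⁻¹, Ea = 89.0 kJ mol⁻¹, ΔH = 13.0 kJ mol⁻¹)
    L + Z → J (k = 2.60 M⁻¹ min⁻¹, Ea = 47.0 kJ mol⁻¹)
    X → Z (k = 0.0630 min⁻¹, Ea = 78.0 kJ mol⁻¹)
    E + G → D (k = 27.0 M⁻¹ min⁻¹, Ea = 45.0 kJ mol⁻¹)
    (constants at 25 °C)

Multiply by the spend time and south-east's 35.9% is worth 4.74 min of epsilon's line out of the 8.0 min on the clock. Its X is down to 0.319% of its charge by then. Now read the same flask at 3.0 min: it holds 29.4%, worth 3.88 min of line, more than its clock shows. The remaining 5.00 min of south-east add just 0.858 min of line.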